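- Decide this flask by one race: does it reach the mark, 5.0% converted, before its catalyst fades?

- teal: Z 0.40 M; L 0.40 M; X 0.60 M; D 1.4 mM; the very flask that is asked about, followed so far
- flask: Z 0.40 M; X 0.600 M; D 1.4 mM; L 0.40 M
teal run (percent of the Z and L together charged): time / min: G / % = 4.00: 4.8; 8.00: 7.3; 12.0: 10.5; 15.0: 9.6; 20.0: 12.4; 25.0: 14.4

(scatter of a reading: 1 percentage point)
1. apparent order in D when 5.0% of the Z and L together are converted (percent change of the rate of making G for one percent more D charged)
2. apparent order in X when 5.0% of the Z and L together are converted (percent change of the rate of making G for one percent more X charged)
3. factor on the rate of making G when 5.0% of the Z and L together are converted if D is charged twice over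
- D is single-handed; Z and L are mirror images of each other, charged as a racemate, each of them at the stated concentration
- no earlier run changes the charge of D; that part of a forecast is a guess
- no earlier run changes the charge of X; that part of a forecast is a guess

- Read the teal run, which is this flask so far. The slope over the first 4.00 min is 2.50 times the slope from 15.0 min to 25.0 min.
- Try a loss in which two D meet and die, a second-order catalyst deactivation. The working share of D is then one over (one plus time over fade time), and the fade time shrinks in step with the charge of D.
- Join the two slopes at their mid-times. This gives a fade time of 10.0 min.
- Object: Z and X run down too. So divide the first and last readings by the mean Z and X left. Their ratio becomes 3.57, and this fade time predicts 3.72. The estimate survives, though the first reading carries 20.8% scatter.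
- Object again: the readings do not prove pairing. Commit to it as a stated choice.
- The early slope puts the mark at 4.17 min. Keep 0.417 as the race number, the time to the mark over the fade time. The working share at the mark is then 70.6%.
- Double D. Time to the mark and fade time both shrink in step with D, so the race number holds. My order in D is one, and the rate rises twice.
- Raise X. The time to the mark shortens while the fade time stays, so more D survives. The order in X is one plus the natural log of (one plus the race number), which is 1.35 by my reckoning.
- The forecast gives 1.15 in D, 0.6 in X and a factor of 2.2. Its ground for X is “No run varies X”.
- The flask gives 1.0 in D, 1.4 in X and a factor of 2.00. The forecast parts from it on X.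

    2 D → E (k = 0.530 M⁻¹ s⁻¹)
    X + D + Z → D + G (k = 0.510 M⁻² s⁻¹)
    X + D + L → D + Q (k = 0.0360 M⁻² s⁻¹)

- The pairing of D into E lifts the order in X: the same flask without that step has 1.1, and the actual flask has 1.4. At the mark, 29.6% of the catalyst is E, and my race number from the teal run is 0.417. In the simulated flask with twice the D, the time to the mark changes by a factor of 0.500. The fade time shrinks in step with the charge of D, so my race number stays 0.417, and the rate at the mark rises by a factor of 2.00.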